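## Retrosynthetic overview

1. The target is reached by global desilylation and allyl-to-prenyl cross-metathesis of a silylated (2S)-flavan. The flavan pyran ring (O1–C2) is closed last, by Mitsunobu inversion of an (R)-benzylic carbinol. The carbinol comes from a ketone by catalytic asymmetric transfer hydrogenation, and the ketone from a ring-B aryllithium and a ring-A Weinreb amide (from umbelliferone).
2. The ring-B bromide carries the finished dihydropyran-cis-diol. It is made first, on a simple bromoarene, by a chiral-acid-catalysed oxa-Povarov-type [4+2] annulation of a catechol ketal with 2,2-dimethyl-1,3-dioxole. This one step forms the aryl–C4 and C3–C2 bonds, the dihydropyran ring and both carbinol stereocentres.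
3. Enabling feature: ring B is a catechol (oxygens on C-3′ and C-4′). O-4′ is the pyran oxygen bound to the gem-dimethyl carbon, and the neighbouring C-5′ carries H. As a 2,2-dimethyl-1,3-benzodioxole, the gem-dimethyl carbon is a latent aryloxocarbenium carbon (2-oxa-diene C5′=C4′–O+=CMe2). Ring opening releases the C-3′ phenol, and the cis-3,4-diol maps onto a cyclic cis-enediol ether. The allyl group on C-2′ (the later prenyl group) blocks the other ortho carbon.
4. Ring order: benzodioxole (temporary) → dihydropyran with cis-fused dioxolane (key step) → flavan pyran ring (Mitsunobu). The flavan centre is set by catalyst and inversion, independently of the diol centres.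

Key step: step 3

Assumption: 2,2-dimethyl-1,3-dioxole is treated as a purchasable cis-enediol equivalent; where it is not stocked, it is made from commercial 2,2-dimethyl-1,3-dioxolan-4-one by reductive acetylation and elimination of acetic acid.

## Route

Step 1
Reactants: 1 4-bromobenzene-1,2-diol
Product: 2 5-bromo-2,2-dimethyl-1,3-benzodioxole
Conditions: 2,2-dimethoxypropane, TsOH·H2O (cat.), toluene, reflux, MeOH removed (4 Å MS)
Reagents that add atoms: 2,2-dimethoxypropane (COC(C)(C)OC)
Why: Acid-catalysed transketalisation of a catechol, driven by removal of methanol, should give the five-membered ketal.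

Step 2
Reactants: 2 5-bromo-2,2-dimethyl-1,3-benzodioxole
Product: 4 4-allyl-5-bromo-2,2-dimethyl-1,3-benzodioxole, via aryllithium 3 (not isolated)
Conditions: LDA, THF, −78 °C; CuBr·SMe2 (10 mol %), allyl bromide, −78 → −30 °C
Reagents that add atoms: allyl bromide (C=CCBr)
Why: Directed ortho-lithiation removes the most acidic proton, flanked by bromine and the ring oxygen, and copper-catalysed allylation of the aryllithium is run below the temperature at which LiBr is lost to the aryne.

Step 3
Reactants: 4 4-allyl-5-bromo-2,2-dimethyl-1,3-benzodioxole; 5 2,2-dimethyl-1,3-dioxole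
Product: 8 (3aR,9bR)-7-allyl-8-bromo-2,2,4,4-tetramethyl-3a,9b-dihydro-4H-[1,3]dioxolo[4,5-c]chromen-6-ol, via aryloxocarbenium ion 6 (not isolated), via dioxolanylium ion 7 (not isolated)
Conditions: chiral confined imidodiphosphorimidate (IDPi) Brønsted acid (5 mol %), 5 (2 equiv, slow addition), CH2Cl2, 5 Å MS, −40 → 0 °C; Et3N quench
Reagents that add atoms: none
Why: Proposed new method: the chiral acid protonates a ketal oxygen of 4 and opens the benzodioxole to the ion pair of aryloxocarbenium ion 6 (a cationic 2-oxa-diene, C7=C7a–O+=CMe2) with the chiral anion, which is held by a hydrogen bond to the phenol released next to it; the enediol ether 5 then adds through one alkene carbon to the ketal carbon (C3–C2 bond, chroman numbering), the dioxolanylium ion 7 so formed is attacked by the ortho carbon C7 (C4–C4a bond), and rearomatisation returns the proton, so the two partners combine without by-product. The closest known reaction types are the Lewis-acid oxa-Povarov annulation of aryl oxocarbenium ions with alkenes, the acid-catalysed addition of ketals to enol ethers, and the chiral-acid-catalysed Povarov reaction of N-aryl iminium ions; not yet shown are a catechol ketal as source of the oxa-diene, a cyclic enediol ether as 2π partner, and control by a chiral counter-anion. The dihydropyran ring closes by a stepwise formal [4+2] annulation whose second bond is a six-membered intramolecular Friedel–Crafts alkylation (6-exo attack of the arene on the C=O+ carbon of 7). C-3 and C-4 should come out cis because both belong to the five-membered dioxole ring and the tethered arene can reach the cation only from the face that carries the new C–C bond; the absolute configuration (3R,4R) is set under catalyst control when anion-bound 6 selects one of the two enantiotopic faces of the reacting alkene carbon of 5, with the catalyst antipode assigned in a trial run on this achiral substrate. The step needs site selectivity between the two ketal oxygens, since only the ion on the oxygen next to C7–H can close: that ion should prevail because the other oxygen is flanked by the allyl group and is the better phenoxide leaving group (meta to bromine), and the allyl group blocks C4 so that no regioisomeric ring can form.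

Step 4
Reactants: 8 (3aR,9bR)-7-allyl-8-bromo-2,2,4,4-tetramethyl-3a,9b-dihydro-4H-[1,3]dioxolo[4,5-c]chromen-6-ol
Product: 9 (3R,4R)-7-allyl-6-bromo-2,2-dimethylchromane-3,4,8-triol
Conditions: AcOH/H2O (4:1), THF, 45 °C
Reagents that add atoms: none
Why: Acid-catalysed ketal hydrolysis is done here, on the robust bromoarene, so that no acid is needed once the 2-arylchroman and prenyl groups are present; weak aqueous acid should leave the benzylic C-4–O bond un-ionised and both stereocentres intact.

Step 5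
Reactants: 9 (3R,4R)-7-allyl-6-bromo-2,2-dimethylchromane-3,4,8-triol
Product: 10 (3R,4R)-7-allyl-6-bromo-3,4,8-tris(tert-butyldimethylsilyloxy)-2,2-dimethylchromane
Conditions: TBSOTf (3.6 equiv), 2,6-lutidine, CH2Cl2, 0 °C → rt
Reagents that add atoms: tert-butyldimethylsilyl triflate (CC(C)(C)[Si](C)(C)OS(=O)(=O)C(F)(F)F)
Why: Silylation with the silyl triflate and a hindered base should cap the hindered phenol and both secondary alcohols without touching a stereocentre.

Step 6
Reactants: 11 7-hydroxy-2H-chromen-2-one (umbelliferone)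
Product: 12 7-hydroxychroman-2-one
Conditions: H2 (1 atm), 10% Pd/C, EtOH/AcOH, rt
Reagents that add atoms: none
Why: Heterogeneous catalytic hydrogenation should saturate the conjugated C3=C4 bond of the coumarin and leave the lactone and arene.

Step 7
Reactants: 12 7-hydroxychroman-2-one
Product: 13 7-(tert-butyldimethylsilyloxy)chroman-2-one
Conditions: TBSCl, imidazole, DMF, rt
Reagents that add atoms: tert-butyldimethylsilyl chloride (CC(C)(C)[Si](C)(C)Cl)
Why: Standard silylation of a phenol.

Step 8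
Reactants: 13 7-(tert-butyldimethylsilyloxy)chroman-2-one
Product: 14 3-[4-(tert-butyldimethylsilyloxy)-2-hydroxyphenyl]-N-methoxy-N-methylpropanamide
Conditions: MeNH(OMe)·HCl, i-PrMgCl, THF, −20 → 0 °C; aq. NH4Cl
Reagents that add atoms: N,O-dimethylhydroxylamine hydrochloride (CNOC.Cl)
Why: Aminolysis of the aryl lactone by the magnesium amide (Weinreb amide formation) should open the ring and free the phenol needed later for ring closure.

Step 9
Reactants: 10 (3R,4R)-7-allyl-6-bromo-3,4,8-tris(tert-butyldimethylsilyloxy)-2,2-dimethylchromane; 14 3-[4-(tert-butyldimethylsilyloxy)-2-hydroxyphenyl]-N-methoxy-N-methylpropanamide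
Product: 16 1-[(3R,4R)-7-allyl-3,4,8-tris(tert-butyldimethylsilyloxy)-2,2-dimethylchroman-6-yl]-3-[4-(tert-butyldimethylsilyloxy)-2-hydroxyphenyl]propan-1-one, via aryllithium 15 (not isolated)
Conditions: 10, n-BuLi, THF, −78 °C; added to 14 pre-treated with i-PrMgCl (1 equiv), THF, −78 → −20 °C; aq. NH4Cl
Reagents that add atoms: none
Why: Bromine–lithium exchange followed by Weinreb ketone synthesis should stop at the ketone because the chelated tetrahedral adduct survives until work-up, the phenol being masked as its magnesium phenoxide.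

Step 10
Reactants: 16 1-[(3R,4R)-7-allyl-3,4,8-tris(tert-butyldimethylsilyloxy)-2,2-dimethylchroman-6-yl]-3-[4-(tert-butyldimethylsilyloxy)-2-hydroxyphenyl]propan-1-one
Product: 17 (1R)-1-[(3R,4R)-7-allyl-3,4,8-tris(tert-butyldimethylsilyloxy)-2,2-dimethylchroman-6-yl]-3-[4-(tert-butyldimethylsilyloxy)-2-hydroxyphenyl]propan-1-ol
Conditions: RuCl[(R,R)-TsDPEN](p-cymene) (2 mol %), HCO2H/Et3N (5:2), CH2Cl2, 30 °C
Reagents that add atoms: none
Why: Noyori–Ikariya asymmetric transfer hydrogenation of the aryl alkyl ketone should deliver hydride to the face that gives the (R)-carbinol under control of the (R,R)-ligand, leaving the allyl group untouched.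

Step 11
Reactants: 17 (1R)-1-[(3R,4R)-7-allyl-3,4,8-tris(tert-butyldimethylsilyloxy)-2,2-dimethylchroman-6-yl]-3-[4-(tert-butyldimethylsilyloxy)-2-hydroxyphenyl]propan-1-ol
Product: 18 (2S)-2-[(3R,4R)-7-allyl-3,4,8-tris(tert-butyldimethylsilyloxy)-2,2-dimethylchroman-6-yl]-7-(tert-butyldimethylsilyloxy)chromane
Conditions: PPh3, DIAD, toluene, 0 °C, 0.02 M
Reagents that add atoms: none
Why: In the intramolecular Mitsunobu etherification the phenoxide should displace the activated benzylic oxygen by SN2 with inversion, turning the (R)-carbinol into the (2S)-flavan centre.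

Step 12
Reactants: 18 (2S)-2-[(3R,4R)-7-allyl-3,4,8-tris(tert-butyldimethylsilyloxy)-2,2-dimethylchroman-6-yl]-7-(tert-butyldimethylsilyloxy)chromane
Product: 19 (2S)-7-(tert-butyldimethylsilyloxy)-2-[(3R,4R)-3,4,8-tris(tert-butyldimethylsilyloxy)-2,2-dimethyl-7-(3-methylbut-2-en-1-yl)chroman-6-yl]chromane
Conditions: Grubbs second-generation catalyst (5 mol %), 2-methyl-2-butene (excess), CH2Cl2, 40 °C
Reagents that add atoms: 2-methyl-2-butene (CC=C(C)C)
Why: Olefin cross-metathesis of the allyl arene with 2-methyl-2-butene should convert allyl into prenyl with loss of propene.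

Step 13
Reactants: 19 (2S)-7-(tert-butyldimethylsilyloxy)-2-[(3R,4R)-3,4,8-tris(tert-butyldimethylsilyloxy)-2,2-dimethyl-7-(3-methylbut-2-en-1-yl)chroman-6-yl]chromane
Product: 20 (3R,4R)-6-[(2S)-7-hydroxychroman-2-yl]-2,2-dimethyl-7-(3-methylbut-2-en-1-yl)chromane-3,4,8-triol
Conditions: TBAF (6 equiv), AcOH (6 equiv), THF, 0 → 40 °C
Reagents that add atoms: none
Why: Buffered fluoride desilylation should remove all four silyl ethers under conditions that touch neither the prenyl group nor a stereocentre.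

## Compound list

1 | 4-bromobenzene-1,2-diol | Oc1ccc(Br)cc1O | starting material
2 | 5-bromo-2,2-dimethyl-1,3-benzodioxole | CC1(C)Oc2ccc(Br)cc2O1 | intermediate
3 | (5-bromo-2,2-dimethyl-1,3-benzodioxol-4-yl)lithium | [Li]c1c(Br)ccc2OC(C)(C)Oc12 | intermediate
4 | 4-allyl-5-bromo-2,2-dimethyl-1,3-benzodioxole | C=CCc1c(Br)ccc2OC(C)(C)Oc12 | intermediate
5 | 2,2-dimethyl-1,3-dioxole | CC1(C)OC=CO1 | starting material
6 | (3-allyl-4-bromo-2-hydroxyphenyl)(propan-2-ylidene)oxonium ion | C=CCc1c(Br)ccc([O+]=C(C)C)c1O | intermediate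
7 | 5-[2-(3-allyl-4-bromo-2-hydroxyphenoxy)propan-2-yl]-2,2-dimethyl-1,3-dioxolan-4-ylium ion (configuration as in 8) | C=CCc1c(Br)ccc(OC(C)(C)[C@@H]2OC(C)(C)[O+]=C2)c1O | intermediate
8 | (3aR,9bR)-7-allyl-8-bromo-2,2,4,4-tetramethyl-3a,9b-dihydro-4H-[1,3]dioxolo[4,5-c]chromen-6-ol | C=CCc1c(Br)cc2c(c1O)OC(C)(C)[C@@H]3OC(C)(C)O[C@H]23 | intermediate
9 | (3R,4R)-7-allyl-6-bromo-2,2-dimethylchromane-3,4,8-triol | C=CCc1c(Br)cc2c(c1O)OC(C)(C)[C@H](O)[C@@H]2O | intermediate
10 | (3R,4R)-7-allyl-6-bromo-3,4,8-tris(tert-butyldimethylsilyloxy)-2,2-dimethylchromane | C=CCc1c(Br)cc2c(c1O[Si](C)(C)C(C)(C)C)OC(C)(C)[C@H](O[Si](C)(C)C(C)(C)C)[C@@H]2O[Si](C)(C)C(C)(C)C | intermediate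
11 | 7-hydroxy-2H-chromen-2-one (umbelliferone) | O=c1ccc2ccc(O)cc2o1 | starting material
12 | 7-hydroxychroman-2-one | O=C1CCc2ccc(O)cc2O1 | intermediate
13 | 7-(tert-butyldimethylsilyloxy)chroman-2-one | CC(C)(C)[Si](C)(C)Oc1ccc2CCC(=O)Oc2c1 | intermediate
14 | 3-[4-(tert-butyldimethylsilyloxy)-2-hydroxyphenyl]-N-methoxy-N-methylpropanamide | CON(C)C(=O)CCc1ccc(O[Si](C)(C)C(C)(C)C)cc1O | intermediate
15 | [(3R,4R)-7-allyl-3,4,8-tris(tert-butyldimethylsilyloxy)-2,2-dimethylchroman-6-yl]lithium | C=CCc1c([Li])cc2c(c1O[Si](C)(C)C(C)(C)C)OC(C)(C)[C@H](O[Si](C)(C)C(C)(C)C)[C@@H]2O[Si](C)(C)C(C)(C)C | intermediate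
16 | 1-[(3R,4R)-7-allyl-3,4,8-tris(tert-butyldimethylsilyloxy)-2,2-dimethylchroman-6-yl]-3-[4-(tert-butyldimethylsilyloxy)-2-hydroxyphenyl]propan-1-one | C=CCc1c(C(=O)CCc3ccc(O[Si](C)(C)C(C)(C)C)cc3O)cc2c(c1O[Si](C)(C)C(C)(C)C)OC(C)(C)[C@H](O[Si](C)(C)C(C)(C)C)[C@@H]2O[Si](C)(C)C(C)(C)C | intermediate
17 | (1R)-1-[(3R,4R)-7-allyl-3,4,8-tris(tert-butyldimethylsilyloxy)-2,2-dimethylchroman-6-yl]-3-[4-(tert-butyldimethylsilyloxy)-2-hydroxyphenyl]propan-1-ol | C=CCc1c([C@H](O)CCc3ccc(O[Si](C)(C)C(C)(C)C)cc3O)cc2c(c1O[Si](C)(C)C(C)(C)C)OC(C)(C)[C@H](O[Si](C)(C)C(C)(C)C)[C@@H]2O[Si](C)(C)C(C)(C)C | intermediate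
18 | (2S)-2-[(3R,4R)-7-allyl-3,4,8-tris(tert-butyldimethylsilyloxy)-2,2-dimethylchroman-6-yl]-7-(tert-butyldimethylsilyloxy)chromane | C=CCc1c([C@@H]3CCc4ccc(O[Si](C)(C)C(C)(C)C)cc4O3)cc2c(c1O[Si](C)(C)C(C)(C)C)OC(C)(C)[C@H](O[Si](C)(C)C(C)(C)C)[C@@H]2O[Si](C)(C)C(C)(C)C | intermediate
19 | (2S)-7-(tert-butyldimethylsilyloxy)-2-[(3R,4R)-3,4,8-tris(tert-butyldimethylsilyloxy)-2,2-dimethyl-7-(3-methylbut-2-en-1-yl)chroman-6-yl]chromane | CC(C)=CCc1c([C@@H]3CCc4ccc(O[Si](C)(C)C(C)(C)C)cc4O3)cc2c(c1O[Si](C)(C)C(C)(C)C)OC(C)(C)[C@H](O[Si](C)(C)C(C)(C)C)[C@@H]2O[Si](C)(C)C(C)(C)C | intermediate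
20 | (3R,4R)-6-[(2S)-7-hydroxychroman-2-yl]-2,2-dimethyl-7-(3-methylbut-2-en-1-yl)chromane-3,4,8-triol | CC(C)=CCc1c([C@@H]2CCc3ccc(O)cc3O2)cc2c(c1O)OC(C)(C)[C@H](O)[C@@H]2O | target

## Step count and risks

Total step count: 13. Longest linear sequence: 10 steps (steps 1–5 and 9–13).

Steps most likely to fail:

**Step 3 (key step).** Three processes may defeat it: the dioxole may be protonated and oligomerise faster than the ketal opens; the ketal may open at the oxygen next to the allyl group, so that the first C–C bond forms on an ion that cannot close; and the chiral anion may discriminate the two faces of the reacting alkene carbon poorly.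

The fallback uses known chemistry, sets out from 4 and comes back at 9. The ketal of 4 is hydrolysed (3 M aq. HCl, dioxane, 80 °C) to 3-allyl-4-bromobenzene-1,2-diol F1. The less hindered hydroxyl, para to bromine, is alkylated with 3-chloro-3-methylbut-1-yne (K2CO3, KI, CuI cat., acetone) to give 2-allyl-3-bromo-6-[(2-methylbut-3-yn-2-yl)oxy]phenol F2. Heating (N,N-diethylaniline, 180 °C; propargyl Claisen rearrangement, 1,5-H shift and 6π-electrocyclisation) should give 7-allyl-6-bromo-2,2-dimethyl-2H-chromen-8-ol F3. Silylation (TBSCl, imidazole) gives tert-butyl[(7-allyl-6-bromo-2,2-dimethyl-2H-chromen-8-yl)oxy]dimethylsilane F4. Jacobsen epoxidation ((R,R)-Mn(salen)Cl, NaOCl, 4-phenylpyridine N-oxide, CH2Cl2, 0 °C) is selective for the conjugated cis-alkene over the allyl group and is expected, by analogy with other 2,2-dimethylchromenes, to give (3R,4R)-7-allyl-6-bromo-8-(tert-butyldimethylsilyloxy)-3,4-epoxy-2,2-dimethylchromane F5. Insertion of CO2 (n-Bu4NBr cat., 70 °C; two inversions at C-4, hence retention) gives (3R,4R)-7-allyl-6-bromo-8-(tert-butyldimethylsilyloxy)-2,2-dimethylchromane-3,4-diyl carbonate F6. Methanolysis (K2CO3 cat., MeOH) removes the carbonate and the aryl silyl ether and gives 9.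

**Step 11 (Mitsunobu).** The benzylic alkoxyphosphonium ion has an oxygen para to it and may ionise before it is displaced, which would erode the configuration (SN1 leakage) or lead to elimination.

The fallback sets out from 16 and comes back at 18; it forms the ring without breaking a bond at the stereocentre. Transfer hydrogenation with the (S,S)-catalyst gives (1S)-1-[(3R,4R)-7-allyl-3,4,8-tris(tert-butyldimethylsilyloxy)-2,2-dimethylchroman-6-yl]-3-[4-(tert-butyldimethylsilyloxy)-2-hydroxyphenyl]propan-1-ol F7. Phenol-selective triflation (PhNTf2, K2CO3, THF) gives 5-(tert-butyldimethylsilyloxy)-2-{(3S)-3-[(3R,4R)-7-allyl-3,4,8-tris(tert-butyldimethylsilyloxy)-2,2-dimethylchroman-6-yl]-3-hydroxypropyl}phenyl trifluoromethanesulfonate F8. Intramolecular Pd-catalysed C–O coupling (Pd2(dba)3, bulky di-tert-butylbiarylphosphine, K3PO4, toluene, 70 °C) should then close the pyran ring with retention and give 18.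

**Step 12 (cross-metathesis).** Ruthenium hydrides may move the allyl double bond into conjugation with the arene, the allyl arene may homodimerise, or turnover may be slow next to the two ortho substituents.

The fallback sets out from 18 and comes back at 19. Oxidative cleavage of the terminal alkene (OsO4 cat., NaIO4, 2,6-lutidine, dioxane/H2O) gives 2-[(3R,4R)-3,4,8-tris(tert-butyldimethylsilyloxy)-6-[(2S)-7-(tert-butyldimethylsilyloxy)chroman-2-yl]-2,2-dimethylchroman-7-yl]acetaldehyde F9. Wittig olefination with isopropylidenetriphenylphosphorane (from isopropyltriphenylphosphonium iodide and n-BuLi, THF, −78 → 0 °C) gives 19.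

## Further compounds

F1 | step 3 | 3-allyl-4-bromobenzene-1,2-diol | C=CCc1c(Br)ccc(O)c1O
F2 | step 3 | 2-allyl-3-bromo-6-[(2-methylbut-3-yn-2-yl)oxy]phenol | C=CCc1c(Br)ccc(OC(C)(C)C#C)c1O
F3 | step 3 | 7-allyl-6-bromo-2,2-dimethyl-2H-chromen-8-ol | C=CCc1c(Br)cc2C=CC(C)(C)Oc2c1O
F4 | step 3 | tert-butyl[(7-allyl-6-bromo-2,2-dimethyl-2H-chromen-8-yl)oxy]dimethylsilane | C=CCc1c(Br)cc2C=CC(C)(C)Oc2c1O[Si](C)(C)C(C)(C)C
F5 | step 3 | (3R,4R)-7-allyl-6-bromo-8-(tert-butyldimethylsilyloxy)-3,4-epoxy-2,2-dimethylchromane | C=CCc1c(Br)cc2c(c1O[Si](C)(C)C(C)(C)C)OC(C)(C)[C@@H]3O[C@H]23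
F6 | step 3 | (3R,4R)-7-allyl-6-bromo-8-(tert-butyldimethylsilyloxy)-2,2-dimethylchromane-3,4-diyl carbonate | C=CCc1c(Br)cc2c(c1O[Si](C)(C)C(C)(C)C)OC(C)(C)[C@@H]3OC(=O)O[C@H]23
F7 | step 11 | (1S)-1-[(3R,4R)-7-allyl-3,4,8-tris(tert-butyldimethylsilyloxy)-2,2-dimethylchroman-6-yl]-3-[4-(tert-butyldimethylsilyloxy)-2-hydroxyphenyl]propan-1-ol | C=CCc1c([C@@H](O)CCc3ccc(O[Si](C)(C)C(C)(C)C)cc3O)cc2c(c1O[Si](C)(C)C(C)(C)C)OC(C)(C)[C@H](O[Si](C)(C)C(C)(C)C)[C@@H]2O[Si](C)(C)C(C)(C)C
F8 | step 11 | 5-(tert-butyldimethylsilyloxy)-2-{(3S)-3-[(3R,4R)-7-allyl-3,4,8-tris(tert-butyldimethylsilyloxy)-2,2-dimethylchroman-6-yl]-3-hydroxypropyl}phenyl trifluoromethanesulfonate | C=CCc1c([C@@H](O)CCc3ccc(O[Si](C)(C)C(C)(C)C)cc3OS(=O)(=O)C(F)(F)F)cc2c(c1O[Si](C)(C)C(C)(C)C)OC(C)(C)[C@H](O[Si](C)(C)C(C)(C)C)[C@@H]2O[Si](C)(C)C(C)(C)C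
F9 | step 12 | 2-[(3R,4R)-3,4,8-tris(tert-butyldimethylsilyloxy)-6-[(2S)-7-(tert-butyldimethylsilyloxy)chroman-2-yl]-2,2-dimethylchroman-7-yl]acetaldehyde | O=CCc1c([C@@H]3CCc4ccc(O[Si](C)(C)C(C)(C)C)cc4O3)cc2c(c1O[Si](C)(C)C(C)(C)C)OC(C)(C)[C@H](O[Si](C)(C)C(C)(C)C)[C@@H]2O[Si](C)(C)C(C)(C)C
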